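## The problem

Target 13 is (2,4-dimethoxyphenyl)(6,7-dimethoxy-1H-isochromen-3-yl)methanone. Its carbonyl carbon joins ring A (the 2,4-dimethoxyphenyl ring, atoms A1–A6 with A1 on the carbonyl) to C3 of a 1H-isochromene built from ring B (the 6,7-dimethoxybenzo ring) and ring C (the pyran ring C1H2–O2–C3=C4). There is no stereocentre, so the synthesis has to control only regiochemistry and oxidation level. Ring C must end with the C3=C4 double bond in place and C1 at the CH2 level. C1 is benzylic and next to oxygen, so a late dehydrogenation of a saturated ring C could run on to the isochromenylium ion or the isocoumarin. The acyl group sits on the oxygen-bearing C3, where an enol ether is not nucleophilic, so C3 has to enter the ketone-forming step as an electrophilic or metal-bound carbon. The O2–C3=C4 enol ether is deactivated by the ketone but still hydrolysable by strong aqueous acid, the cross-conjugated enone accepts nucleophiles, and four aryl methyl ethers rule out hard Lewis acids late in the route. The enabling feature is in ring A: its oxygens stand at A2 and A4, ortho and para to A1, which is the 1,3-dioxygen pattern of an acetoacetate-derived four-carbon diene. Ring A can therefore be assembled on an alkynyl ketone whose two alkyne carbons become A1 and A6.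

## Retrosynthesis

**13 from 12.** The A4 O–CH3 bond is cut first, giving phenol 12. This cut is chosen because the ring A construction below delivers A4 as a free hydroxyl and A2 as a methyl ether. The phenol is para to the ketone, acidic and unhindered, so the forward step is a plain O-methylation that leaves C1H2 and the enol ether alone.

**12 from 6 and 9.** Ring A is opened at A1–A2 and A5–A6. This leaves ynone 6, which supplies A1 and A6 together with the ketone and rings B and C, and diene 9, which supplies A2–A5 with both oxygens. The neighbouring cuts at the ketone (acylating a ready-made dimethoxyarene, or adding an aryl-metal reagent) need Lewis acids or strong nucleophiles next to the ring C enol ether. The benzannulation is thermal and neutral, and its regiochemistry is fixed by the polarity of the partners. The forward reaction must pass through cycloadduct 10 and silyl ether 11 to the arene. It must also choose the alkyne over the C3=C4 bond and over the carbonyl group.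

**6 from 5.** The terminal alkyne C–H is traced to a C–Si bond. Silyl ynone 5 is the form in which the alkyne can be introduced as a monoprotected acetylene without double coupling. The forward step is a protodesilylation mild enough to spare the terminal ynone it releases.

**5 from 3 and 4.** Both bonds to the ketone carbon (C3–CO and CO–alkyne) are cut, and the carbonyl carbon is supplied as carbon monoxide. This leaves triflate 3 and trimethylsilylacetylene 4. A C3 anion of a 1H-isochromene is not accessible, because the C1 hydrogens would compete. An electrophilic C3 as an enol triflate is accessible, and it fixes the position of the ring C double bond. The forward reaction is a three-component carbonylative alkynylation in which CO insertion must outrun direct coupling.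

**3 from 1.** The O–S bond is cut, leading through enolate 2 to lactone 1. The lactone already holds rings B and C, both ring B methoxy groups and C1 at the right oxidation level, and its carbonyl carbon is C3. Enolisation towards the benzylic C4 creates C3=C4 without any oxidation step. The forward step must give O- and not C-sulfonylation and a product that survives isolation.

**9 from 7.** The O–Si bond of the diene is cut, leading through dienolate 8 to 4,4-dimethoxybut-3-en-2-one 7. This enone carries all four carbons and both methoxy groups. The forward step is a kinetic enol silylation of the only enolisable position.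

## Roads not taken

Alternative 1: Ring B is disconnected at C4–C4a and C1–C8a, so that it arrives as symmetric 4,5-dimethoxybenzyne.
- **Forward key step.** 2-Iodo-4,5-dimethoxyphenyl trifluoromethanesulfonate A1 would give the aryne by iodine–magnesium exchange. The alkynylmagnesium derived from 2-(2,4-dimethoxyphenyl)-2-ethynyl-1,3-dioxolane A2 would add to it, and DMF would formylate the ortho-arylmagnesium to give 2-{[2-(2,4-dimethoxyphenyl)-1,3-dioxolan-2-yl]ethynyl}-4,5-dimethoxybenzaldehyde A3.
- **Merits.** The symmetric aryne poses no regiochemical question, ring A is bought intact, and two C–C bonds form in one flask.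
- **Weak points.** The step closes no ring. Ring C still needs aldehyde reduction, a 6-endo hydroalkoxylation of the alkyne and ketal hydrolysis. The electron-rich ring B stabilises positive charge at C4 and the ketal withdraws at C3, so 5-exo closure to an alkylidene phthalan is the likely course. Ketal A2 must be made from an ynone that tends to add the diol in conjugate fashion. The alkylmagnesium used for the exchange competes for the aryne. The count is about eight to nine steps.
- **Comparison.** This road is better in needing no moisture-sensitive diene and no construction of ring A. The chosen plan offers instead a purchased, closed ring C with no cyclisation regiochemistry, and six steps.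

Alternative 2: Ring C is cut at C3–C4 and C1–O2.
- **Forward key step.** Irradiation of 4,5-dimethoxy-2-methylbenzaldehyde A4 would give the hydroxy-o-quinodimethane. This would add across the aldehyde C=O of 2-(2,4-dimethoxyphenyl)-2-oxoacetaldehyde A5 and close ring C as racemic 3-(2,4-dimethoxybenzoyl)-6,7-dimethoxyisochroman-1-ol A6, a mixture of lactol epimers whose centres are erased later.
- **Merits.** Both arenes are bought complete, no protecting group is needed, and the route is shorter on paper (about four to five steps). In step economy it is better than the chosen plan.
- **Weak points.** Photoenols are normally trapped by electron-poor alkenes, and capture by a carbonyl group is much less secure. A5 and A6 are aryl ketones that absorb in the same region and can undergo photoreduction or cleavage. A6 is at the wrong oxidation level twice. C1 must be reduced ionically without reducing the electron-rich aryl ketone, and C3–C4 must be dehydrogenated next to the oxidation-prone C1.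
- **Comparison.** The chosen plan is longer. It offers instead a key step of a known reaction type and a ring C that is at the correct oxidation level from the first step.

Alternative 3: The O2–C3 and C3–C4 bonds are cut.
- **Forward key step.** The carbenoid from 2-diazo-1-(2,4-dimethoxyphenyl)ethan-1-one A7 and Rh2(OAc)4 would be captured by the oxygen of 5,6-dimethoxy-1,3-dihydroisobenzofuran A8. A [1,2]-shift of a benzylic carbon (Stevens rearrangement) would then expand the ring to racemic (6,7-dimethoxy-3,4-dihydro-1H-isochromen-3-yl)(2,4-dimethoxyphenyl)methanone A9.
- **Merits.** The symmetric phthalan removes regiochemistry, two skeletal bonds form at once, and the step count (about five) matches or beats the chosen plan.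
- **Weak points.** Intermolecular oxonium ylide formation competes with insertion into the doubly activated benzylic C–H bonds of A8 and with carbene dimerisation. The ortho-methoxy group of A7 can trap the carbenoid intramolecularly to give a benzofuranone. A9 still needs dehydrogenation at C3–C4 beside the sensitive C1.
- **Comparison.** The chosen plan needs a labile triflate and a labile ynone. In return it creates C3=C4 by enolisation and not by oxidation, and its key step has no competing carbene pathway.

Key step: step 5

Assumption: 4,4-dimethoxybut-3-en-2-one 7 (the dimethyl acetal of acetylketene) is taken to be a purchasable catalogue compound, like lactone 1 and alkyne 4.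

Step 1
Reactants: 1 6,7-dimethoxyisochroman-3-one
Product: 3 6,7-dimethoxy-1H-isochromen-3-yl trifluoromethanesulfonate, via potassium enolate 2 (not isolated)
Conditions: KN(SiMe3)2, THF–DMPU, −78 °C; then PhNTf2, −78 → −20 °C; quick filtration through Et3N-treated silica
Reagents that add atoms: N-phenylbis(trifluoromethanesulfonimide) (PhNTf2), O=S(=O)(N(c1ccccc1)S(=O)(=O)C(F)(F)F)C(F)(F)F
Why: Enol triflate formation from a lactone: the base removes a benzylic C4 proton α to the carbonyl, and enolate 2, whose new C3=C4 bond is conjugated with ring B, is sulfonylated on oxygen to give the cyclic ketene acetal triflate. The product is kept cold and base-buffered because hydrolysis returns it to 1.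

Step 2
Reactants: 3 6,7-dimethoxy-1H-isochromen-3-yl trifluoromethanesulfonate, 4 trimethylsilylacetylene
Product: 5 1-(6,7-dimethoxy-1H-isochromen-3-yl)-3-(trimethylsilyl)prop-2-yn-1-one
Conditions: Pd(OAc)2 (5 mol %), Ph2P(CH2)3PPh2 (dppp), Et3N, CO (1 atm), DMF, 50 °C
Reagents that add atoms: carbon monoxide, [C-]#[O+]
Why: Carbonylative Sonogashira coupling: zerovalent palladium inserts into the C3–OTf bond, CO insertion gives the acylpalladium species, and the amine-activated alkyne 4 is acylated. Enol triflates are established partners for this ynone synthesis, and the chelating phosphine under CO holds back direct alkynylation.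

Step 3
Reactants: 5 1-(6,7-dimethoxy-1H-isochromen-3-yl)-3-(trimethylsilyl)prop-2-yn-1-one
Product: 6 1-(6,7-dimethoxy-1H-isochromen-3-yl)prop-2-yn-1-one
Conditions: Na2B4O7·10H2O (cat.), MeOH–H2O–THF, 20 °C
Reagents that add atoms: none
Why: Protodesilylation of a silyl ynone: the acyl group makes the alkynyl carbon a good leaving group from silicon, so a weakly basic borate buffer cleaves the C–Si bond without building up the methoxide concentration that would add to the ynone.

Step 4
Reactants: 7 4,4-dimethoxybut-3-en-2-one
Product: 9 1,1-dimethoxy-3-(trimethylsilyloxy)buta-1,3-diene, via lithium dienolate 8 (not isolated)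
Conditions: LiN(iPr)2 (commercial solution), THF, −78 °C; then Me3SiCl, −78 → 0 °C; distillation under reduced pressure
Reagents that add atoms: chlorotrimethylsilane, C[Si](C)(C)Cl
Why: Silyl enol ether formation: kinetic deprotonation of the acetyl CH3, the only enolisable position, and O-silylation of the cross-conjugated dienolate 8. The ketene acetal end is untouched by the non-nucleophilic amide base.

Step 5
Reactants: 6 1-(6,7-dimethoxy-1H-isochromen-3-yl)prop-2-yn-1-one, 9 1,1-dimethoxy-3-(trimethylsilyloxy)buta-1,3-diene
Product: 12 (6,7-dimethoxy-1H-isochromen-3-yl)(4-hydroxy-2-methoxyphenyl)methanone, via cyclohexadiene cycloadduct 10 (not isolated), via aryl silyl ether 11 (not isolated)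
Conditions: PhMe, 0 → 60 °C; then 0.1 M HCl, THF, 0 °C
Reagents that add atoms: none
Why: Diene 9 is a vinylogous ketene acetal with its largest HOMO coefficient at the CH2 terminus and ynone 6 has its largest LUMO coefficient at the unsubstituted alkyne carbon, so CH2 bonds to the terminal carbon (A5–A6) and the acetal carbon to the acyl-bearing carbon (A1–A2), either in a strongly asynchronous concerted [4+2] step or by Michael addition followed by collapse of the allenolate onto the dimethoxy-stabilised allyl cation. The resulting cyclohexa-1,4-diene 10 aromatises by 1,4-loss of methanol (from the acetal carbon and the ring CH2) to silyl ether 11, and dilute acid cleaves the aryl O–Si bond to give phenol 12. The closest known reaction type is the Diels–Alder benzannulation of 1,1-dialkoxy-3-silyloxybuta-1,3-dienes with acetylenic ketones and esters, which gives 4-hydroxy-2-alkoxyaryl carbonyl compounds. Ring A closes by the intermolecular [4+2] cycloaddition itself, both ring bonds forming in the same six-membered closure. No stereocentre is created, since the only sp3 ring carbons of 10 are a CH2 and a C(OMe)2 group and both become aromatic. The step needs regioselectivity (oxygen at A2 and A4) and site selectivity (the alkyne, not C3=C4 of ring C or the C=O group): the first follows from the matched polarisation of the partners and the unhindered alkyne terminus, the second from C3=C4 being trisubstituted, oxygen-substituted and conjugated to ring B, and from the absence of a Lewis acid that would promote hetero-Diels–Alder addition at the carbonyl. Because the acetal carbon can lose only methanol, A2 keeps its methoxy group while A4 emerges as the free phenol.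

Step 6
Reactants: 12 (6,7-dimethoxy-1H-isochromen-3-yl)(4-hydroxy-2-methoxyphenyl)methanone
Product: 13 (2,4-dimethoxyphenyl)(6,7-dimethoxy-1H-isochromen-3-yl)methanone
Conditions: MeI, K2CO3, acetone, 50 °C
Reagents that add atoms: iodomethane, CI
Why: Williamson ether synthesis: the phenol para to the ketone is the only acidic site and its phenoxide is methylated on oxygen. The ketone has no enolisable α-hydrogen, and the enol ether and C1H2 are inert to K2CO3.

## Compound list

1 | 6,7-dimethoxyisochroman-3-one | COc1cc2c(cc1OC)COC(=O)C2 | starting material
2 | potassium 6,7-dimethoxy-1H-isochromen-3-olate | [K+].[O-]C1=Cc2cc(OC)c(OC)cc2CO1 | intermediate (not isolated)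
3 | 6,7-dimethoxy-1H-isochromen-3-yl trifluoromethanesulfonate | COc1cc2c(cc1OC)COC(OS(=O)(=O)C(F)(F)F)=C2 | intermediate
4 | trimethylsilylacetylene | C#C[Si](C)(C)C | starting material
5 | 1-(6,7-dimethoxy-1H-isochromen-3-yl)-3-(trimethylsilyl)prop-2-yn-1-one | COc1cc2c(cc1OC)COC(C(=O)C#C[Si](C)(C)C)=C2 | intermediate
6 | 1-(6,7-dimethoxy-1H-isochromen-3-yl)prop-2-yn-1-one | C#CC(=O)C1=Cc2cc(OC)c(OC)cc2CO1 | intermediate
7 | 4,4-dimethoxybut-3-en-2-one | CC(=O)C=C(OC)OC | starting material
8 | lithium 4,4-dimethoxybuta-1,3-dien-2-olate | [Li+].[O-]C(=C)C=C(OC)OC | intermediate (not isolated)
9 | 1,1-dimethoxy-3-(trimethylsilyloxy)buta-1,3-diene | C=C(O[Si](C)(C)C)C=C(OC)OC | intermediate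
10 | [6,6-dimethoxy-4-(trimethylsilyloxy)cyclohexa-1,4-dien-1-yl](6,7-dimethoxy-1H-isochromen-3-yl)methanone | COC1(OC)C=C(O[Si](C)(C)C)CC=C1C(=O)C1=Cc2cc(OC)c(OC)cc2CO1 | intermediate (not isolated)
11 | (6,7-dimethoxy-1H-isochromen-3-yl)[2-methoxy-4-(trimethylsilyloxy)phenyl]methanone | COc1cc(O[Si](C)(C)C)ccc1C(=O)C1=Cc2cc(OC)c(OC)cc2CO1 | intermediate (not isolated)
12 | (6,7-dimethoxy-1H-isochromen-3-yl)(4-hydroxy-2-methoxyphenyl)methanone | COc1cc(O)ccc1C(=O)C1=Cc2cc(OC)c(OC)cc2CO1 | intermediate
13 | (2,4-dimethoxyphenyl)(6,7-dimethoxy-1H-isochromen-3-yl)methanone | COc1ccc(C(=O)C2=Cc3cc(OC)c(OC)cc3CO2)c(OC)c1 | target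

## Step count and risk

Total step count: 6. Longest linear sequence: 5 steps (steps 1, 2, 3, 5, 6). Step 4 makes the diene on a one-step side branch that joins at step 5.

**Step 5 (key step).** The diene may be lost to hydrolysis or silyl transfer before it meets the ynone. The first bond may form at A6 by Michael addition without ring closure, or the terminal ynone may oligomerise. All of this comes from pairing a very moisture-sensitive ketene acetal with an acceptor that has several electrophilic sites. The fallback gives up the construction of ring A and buys it. It sets out from triflate 3: a carbonylative Suzuki–Miyaura coupling with (2,4-dimethoxyphenyl)boronic acid under CO (PdCl2(dppf), K2CO3, anisole, 1 atm CO, 80 °C) would give target 13 directly. It rejoins the route at 13 and makes no compound outside the route (F0).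

**Step 2.** Direct alkynylation without CO insertion may outrun carbonylation, or the triflate may be solvolysed back to the lactone in the warm amine medium. The fallback separates the carbonylation from the introduction of the alkyne. It sets out from triflate 3. Aminocarbonylation with N,O-dimethylhydroxylamine hydrochloride and CO (Pd(OAc)2, Xantphos, Et3N, toluene, 1 atm CO) would give N,6,7-trimethoxy-N-methyl-1H-isochromene-3-carboxamide F1. Ethynylmagnesium bromide (THF, −78 → 0 °C, inverse quench into cold aqueous NaHSO4) would then convert it into ynone 6. The route is rejoined at 6 and step 3 is bypassed.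

**Step 1.** The ketene acetal triflate may revert to the lactone by hydrolysis during isolation, or sulfonylation may go to carbon. The fallback changes the class of electrophile and the way the ketone is built. It sets out from lactone 1. Trapping enolate 2 with diphenyl chlorophosphate would give the chromatographable 6,7-dimethoxy-1H-isochromen-3-yl diphenyl phosphate F2. Methoxycarbonylation (Pd(PPh3)4, CO, MeOH, Et3N, DMF) would give methyl 6,7-dimethoxy-1H-isochromene-3-carboxylate F3. N,O-Dimethylhydroxylamine hydrochloride and iPrMgCl would convert the ester into N,6,7-trimethoxy-N-methyl-1H-isochromene-3-carboxamide F1, and ethynylmagnesium bromide would then give 6, where the route is rejoined.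

**Step 3.** Methanol or water may add in conjugate fashion to the freed terminal ynone, or base may induce its oligomerisation, in competition with C–Si cleavage. The fallback never places silicon on the alkyne. It sets out from triflate 3: a carbonylative Stille coupling with tributyl(ethynyl)stannane under neutral conditions (Pd(PPh3)4, LiCl, THF, 1 atm CO, 50 °C) would give 6 directly. It rejoins the route at 6 and makes no compound outside the route (F0).

## Further compounds

F0 | step 5 | none | none
F1 | step 2 | N,6,7-trimethoxy-N-methyl-1H-isochromene-3-carboxamide | CON(C)C(=O)C1=Cc2cc(OC)c(OC)cc2CO1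
F2 | step 1 | 6,7-dimethoxy-1H-isochromen-3-yl diphenyl phosphate | COc1cc2c(cc1OC)COC(OP(=O)(Oc1ccccc1)Oc1ccccc1)=C2
F3 | step 1 | methyl 6,7-dimethoxy-1H-isochromene-3-carboxylate | COC(=O)C1=Cc2cc(OC)c(OC)cc2CO1
F0 | step 3 | none | none
A1 | alternative 1 | 2-iodo-4,5-dimethoxyphenyl trifluoromethanesulfonate | COc1cc(I)c(OS(=O)(=O)C(F)(F)F)cc1OC
A2 | alternative 1 | 2-(2,4-dimethoxyphenyl)-2-ethynyl-1,3-dioxolane | COc1ccc(C2(C#C)OCCO2)c(OC)c1
A3 | alternative 1 | 2-{[2-(2,4-dimethoxyphenyl)-1,3-dioxolan-2-yl]ethynyl}-4,5-dimethoxybenzaldehyde | COc1ccc(C2(C#Cc3cc(OC)c(OC)cc3C=O)OCCO2)c(OC)c1
A4 | alternative 2 | 4,5-dimethoxy-2-methylbenzaldehyde | COc1cc(C)c(C=O)cc1OC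
A5 | alternative 2 | 2-(2,4-dimethoxyphenyl)-2-oxoacetaldehyde | COc1ccc(C(=O)C=O)c(OC)c1
A6 | alternative 2 | racemic 3-(2,4-dimethoxybenzoyl)-6,7-dimethoxyisochroman-1-ol, lactol epimers (one stereoisomer drawn) | COc1ccc(C(=O)[C@@H]2Cc3cc(OC)c(OC)cc3[C@H](O)O2)c(OC)c1
A7 | alternative 3 | 2-diazo-1-(2,4-dimethoxyphenyl)ethan-1-one | COc1ccc(C(=O)C=[N+]=[N-])c(OC)c1
A8 | alternative 3 | 5,6-dimethoxy-1,3-dihydroisobenzofuran | COc1cc2c(cc1OC)COC2
A9 | alternative 3 | racemic (6,7-dimethoxy-3,4-dihydro-1H-isochromen-3-yl)(2,4-dimethoxyphenyl)methanone (one enantiomer drawn) | COc1ccc(C(=O)[C@H]2Cc3cc(OC)c(OC)cc3CO2)c(OC)c1
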